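**Retrosynthetic overview**

- The target is cut back to 1-hydroxypinoresinol; the C8 acetate comes from peracetylation followed by aminolysis of the two aryl acetates.
- 1-Hydroxypinoresinol is cut at the two benzylic C–O bonds, C7–O (ring B: C7–O–C9'–C8'–C8) and C7'–O (ring A: C7'–O–C9–C8–C8'). This gives (2S,3S)-2,3-bis(4-hydroxy-3-methoxybenzyl)butane-1,2,4-triol. Forward, DDQ converts both 4-hydroxybenzyl CH2 groups into p-quinone methides and both rings close in the same flask, so rings A and B form together and last.
- The feature relied on: the chain C9–C8(O)–C8'–C9' is L-malic acid carbon for carbon, with its carbinol stereocentre as C8. C7 and C7' are CH2 groups para to a phenol (latent quinone methide carbons), each five atoms from a primary hydroxyl.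
- The triol comes from L-malic acid: C8'–C7' by Fráter–Seebach benzylation (anti), C8–C7 by benzylation of the pivalaldehyde dioxolanone (retention), then LiAlH4 and hydrogenolysis. The benzylic bromide comes from O-benzylvanillin.

Key step: step 10

Remark on the chemistry: lignan numbering is used throughout (C8 = acetoxy bridgehead, C7 and C9 its ArCH and OCH2 neighbours; C8' = CH bridgehead, C7' and C9' its ArCH and OCH2 neighbours). Read this way the target is (7R,8S,7'S,8'R), with the C8 oxygen, H8' and both aryl groups on the convex face of the cis-fused bicycle. The butanetriol that maps onto it is (2S,3S). The C8' descriptor is R in the malate esters and S in the triol only because the CIP priorities change on reduction; the centre is not inverted.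

**Route**

Step 1
Reactants: 1 4-(benzyloxy)-3-methoxybenzaldehyde (O-benzylvanillin)
Product: 2 [4-(benzyloxy)-3-methoxyphenyl]methanol
Conditions: NaBH4, MeOH–THF, 0 °C
Reagents that add atoms: none
Why: Chemoselective NaBH4 hydride reduction of the aryl aldehyde gives the benzylic alcohol, and the benzyl aryl ether is inert.

Step 2
Reactants: 2 [4-(benzyloxy)-3-methoxyphenyl]methanol
Product: 3 1-(benzyloxy)-4-(bromomethyl)-2-methoxybenzene
Conditions: PBr3 (0.4 equiv), Et2O, 0 °C
Reagents that add atoms: phosphorus tribromide, BrP(Br)Br
Why: Bromide displacement on the phosphite ester of an electron-rich benzylic alcohol (alcohol to bromide with PBr3) is fast at 0 °C and leaves both aryl ethers untouched; the bromide should be used soon after it is made.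

Step 3
Reactants: 4 L-malic acid
Product: 5 dimethyl (S)-malate
Conditions: MeOH, HCl (anhydrous, cat.), rt
Reagents that add atoms: methanol, CO
Why: Fischer esterification converts both carboxyl groups, and the C2 stereocentre is not enolisable under these conditions.

Step 4
Reactants: 5 dimethyl (S)-malate; 3 1-(benzyloxy)-4-(bromomethyl)-2-methoxybenzene
Product: 7 dimethyl (2S,3R)-3-{[4-(benzyloxy)-3-methoxyphenyl]methyl}-2-hydroxybutanedioate, via dilithium alkoxide–enolate 6 (not isolated)
Conditions: LiN(SiMe3)2 (2.2 equiv), THF, −78 → −20 °C; then 3, −78 → −10 °C; AcOH quench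
Reagents that add atoms: none
Why: Fráter–Seebach alkylation: the lithium-chelated alkoxide–enolate 6 takes the benzylic bromide at C3 on the face anti to the ester group on the carbinol carbon, so the C8'–C7' bond forms anti to the hydroxyl and the new centre is 3R (the later C8'); the minor syn isomer should be removable by chromatography.

Step 5
Reactants: 7 dimethyl (2S,3R)-3-{[4-(benzyloxy)-3-methoxyphenyl]methyl}-2-hydroxybutanedioate
Product: 8 (2S,3R)-3-{[4-(benzyloxy)-3-methoxyphenyl]methyl}-2-hydroxybutanedioic acid
Conditions: LiOH (3 equiv), THF–H2O, 0 °C → rt; then 1 M HCl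
Reagents that add atoms: lithium hydroxide, [Li+].[OH-]
Why: Saponification (ester hydrolysis by hydroxide) at or below room temperature gives the dicarboxylate, whose carboxylate groups protect the C3–H against enolisation, so both stereocentres are kept.

Step 6
Reactants: 8 (2S,3R)-3-{[4-(benzyloxy)-3-methoxyphenyl]methyl}-2-hydroxybutanedioic acid; 9 pivalaldehyde
Product: 10 (2R)-3-[4-(benzyloxy)-3-methoxyphenyl]-2-[(2S,4S)-2-tert-butyl-5-oxo-1,3-dioxolan-4-yl]propanoic acid
Conditions: 9 (3 equiv), cat. TsOH·H2O, cat. H2SO4, pentane, reflux, azeotropic removal of H2O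
Reagents that add atoms: none
Why: Seebach acetalisation of the α-hydroxy acid unit (first stage of the self-regeneration of stereocentres) closes the five-membered dioxolanone in preference to the six-membered acetal of the β-carboxyl group, and under equilibrating acid catalysis C8 sets the new acetal centre 2S, with tert-butyl and the side chain cis.

Step 7
Reactants: 10 the cis-dioxolanone acid; 3 1-(benzyloxy)-4-(bromomethyl)-2-methoxybenzene
Product: 12 (2R)-3-[4-(benzyloxy)-3-methoxyphenyl]-2-[(2S,4S)-4-{[4-(benzyloxy)-3-methoxyphenyl]methyl}-2-tert-butyl-5-oxo-1,3-dioxolan-4-yl]propanoic acid, via dilithium enolate–carboxylate 11 (not isolated)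
Conditions: LiN(SiMe3)2 (2.2 equiv), THF–DMPU, −78 °C; then 3, −78 → −30 °C; AcOH quench
Reagents that add atoms: none
Why: Seebach alkylation of a dioxolanone enolate (self-regeneration of stereocentres): the second equivalent of base enolises the ring C–H of the lithium carboxylate, and the bromide enters trans to the tert-butyl group, where the hydrogen was, so the quaternary C8 forms with overall retention.

Step 8
Reactants: 12 the dibenzylated dioxolanone acid
Product: 13 (2S,3S)-2,3-bis{[4-(benzyloxy)-3-methoxyphenyl]methyl}butane-1,2,4-triol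
Conditions: LiAlH4, THF, 0 °C → reflux; aq. KNaC4H4O6 work-up
Reagents that add atoms: none
Why: LiAlH4 reduction turns the carboxylic acid into C9'H2OH and the dioxolanone carbonyl into C9H2OH, while the acetal collapses to the tertiary alkoxide and pivalaldehyde (reduced on to neopentyl alcohol); no stereocentre is touched and the aryl benzyl ethers survive.

Step 9
Reactants: 13 (2S,3S)-2,3-bis{[4-(benzyloxy)-3-methoxyphenyl]methyl}butane-1,2,4-triol
Product: 14 (2S,3S)-2,3-bis[(4-hydroxy-3-methoxyphenyl)methyl]butane-1,2,4-triol
Conditions: H2 (1 atm), Pd/C, EtOAc–MeOH, rt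
Reagents that add atoms: none
Why: Catalytic hydrogenolysis over Pd/C cleaves only the two O-benzyl aryl ethers, since the molecule holds no other benzylic carbon–heteroatom bond or reducible group.

Step 10
Reactants: 14 (2S,3S)-2,3-bis[(4-hydroxy-3-methoxyphenyl)methyl]butane-1,2,4-triol
Product: 16 (7R,8S,7'S,8'R)-1-hydroxypinoresinol, via bis(p-quinone methide) 15 (not isolated)
Conditions: DDQ (2.0 equiv, slow addition as a solution), 1,4-dioxane (0.01 M), 15–20 °C, Ar, dark
Reagents that add atoms: none
Why: DDQ removes a hydride from each benzylic CH2 para to a free phenol (charge-transfer complex, then loss of the phenolic proton) to give the two p-quinone methide units of 15; the primary C9'–OH then adds to C7 and the primary C9–OH adds to C7' with rearomatisation, so ring B (C7–O–C9'–C8'–C8) and ring A (C7'–O–C9–C8–C8') each close by 5-exo-trig conjugate addition. The closest known reaction is the DDQ (or Ag2O) dehydrogenation of 4-hydroxy-3-methoxybenzyl groups in dibenzylbutanediol lignans with capture of the quinone methide by a CH2OH group to give 7,9'-epoxylignans, run here twice in one flask. The cis ring fusion is fixed by the preset C8 and C8' centres; C7 is set by closure with the flat quinone methide anti to C9 on C8 (aryl cis to the C8 hydroxyl), and C7' likewise anti to C9' on C8' (aryl cis to H8'), which places both aryl groups on the convex face. The step needs oxygen capture to beat attack by the other guaiacyl ring (aryltetralin) and tautomerisation of the C7' quinone methide to a styrene; the five-membered transition state with a primary alcohol, the neutral aprotic medium and high dilution should secure this, and the tertiary C8–OH can only give three- or four-membered rings. It also needs the oxidation to stop at the ether stage, which the exact 2.0 equiv of DDQ, its slow addition and the concave-face position of H7 and H7' in the bicycle (poorly accessible to the oxidant) are meant to secure.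

Step 11
Reactants: 16 1-hydroxypinoresinol
Product: 17 1-acetoxypinoresinol 4,4'-di-O-acetate (triacetate)
Conditions: Ac2O (excess), Et3N, DMAP, CH2Cl2, rt → 40 °C
Reagents that add atoms: acetic anhydride, CC(=O)OC(C)=O
Why: 4-Dimethylaminopyridine-catalysed acylation (Steglich-type) should acetylate both phenols at once and the hindered tertiary C8 hydroxyl more slowly, under basic conditions that cannot ionise the benzylic ether bonds at C7 and C7'.

Step 12
Reactants: 17 1-acetoxypinoresinol 4,4'-di-O-acetate
Product: 18 1-acetoxypinoresinol (target)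
Conditions: pyrrolidine (2.5 equiv), CH2Cl2, 0 °C
Reagents that add atoms: none
Why: Chemoselective aminolysis: aryl acetates are activated esters that pyrrolidine cleaves at 0 °C, whereas the tertiary alkyl acetate at C8 is unreactive, so only the two phenols are set free and no stereocentre is touched.

**Compound list**

1 | 4-(benzyloxy)-3-methoxybenzaldehyde (O-benzylvanillin) | COc1cc(C=O)ccc1OCc1ccccc1 | starting material
2 | [4-(benzyloxy)-3-methoxyphenyl]methanol | COc1cc(CO)ccc1OCc1ccccc1 | intermediate
3 | 1-(benzyloxy)-4-(bromomethyl)-2-methoxybenzene | COc1cc(CBr)ccc1OCc1ccccc1 | intermediate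
4 | L-malic acid, (S)-2-hydroxybutanedioic acid | OC(=O)C[C@H](O)C(=O)O | starting material
5 | dimethyl (S)-malate | COC(=O)C[C@H](O)C(=O)OC | intermediate
6 | dilithium alkoxide–enolate of 5 (enolate oxygen cis to C2; formed in the flask, not isolated) | COC(=O)[C@@H]([O-])/C=C(\[O-])OC.[Li+].[Li+] | intermediate
7 | dimethyl (2S,3R)-3-{[4-(benzyloxy)-3-methoxyphenyl]methyl}-2-hydroxybutanedioate | COC(=O)[C@@H](O)[C@@H](Cc1ccc(OCc2ccccc2)c(OC)c1)C(=O)OC | intermediate
8 | (2S,3R)-3-{[4-(benzyloxy)-3-methoxyphenyl]methyl}-2-hydroxybutanedioic acid | OC(=O)[C@@H](O)[C@@H](Cc1ccc(OCc2ccccc2)c(OC)c1)C(=O)O | intermediate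
9 | pivalaldehyde (2,2-dimethylpropanal) | CC(C)(C)C=O | starting material
10 | (2R)-3-[4-(benzyloxy)-3-methoxyphenyl]-2-[(2S,4S)-2-tert-butyl-5-oxo-1,3-dioxolan-4-yl]propanoic acid (tert-butyl and side chain cis) | CC(C)(C)[C@H]1O[C@@H]([C@@H](Cc2ccc(OCc3ccccc3)c(OC)c2)C(=O)O)C(=O)O1 | intermediate
11 | dilithium enolate–carboxylate of 10 (formed in the flask, not isolated) | CC(C)(C)[C@H]1OC(=C([O-])O1)[C@@H](Cc2ccc(OCc3ccccc3)c(OC)c2)C(=O)[O-].[Li+].[Li+] | intermediate
12 | (2R)-3-[4-(benzyloxy)-3-methoxyphenyl]-2-[(2S,4S)-4-{[4-(benzyloxy)-3-methoxyphenyl]methyl}-2-tert-butyl-5-oxo-1,3-dioxolan-4-yl]propanoic acid (new benzyl trans to tert-butyl) | CC(C)(C)[C@H]1O[C@@](Cc2ccc(OCc3ccccc3)c(OC)c2)([C@@H](Cc4ccc(OCc5ccccc5)c(OC)c4)C(=O)O)C(=O)O1 | intermediate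
13 | (2S,3S)-2,3-bis{[4-(benzyloxy)-3-methoxyphenyl]methyl}butane-1,2,4-triol | COc1cc(C[C@@H](CO)[C@](O)(CO)Cc2ccc(OCc3ccccc3)c(OC)c2)ccc1OCc1ccccc1 | intermediate
14 | (2S,3S)-2,3-bis[(4-hydroxy-3-methoxyphenyl)methyl]butane-1,2,4-triol | COc1cc(C[C@@H](CO)[C@](O)(CO)Cc2ccc(O)c(OC)c2)ccc1O | intermediate
15 | bis(p-quinone methide) of 14: C7 and C7' are sp2 carbons exocyclic to 3-methoxy-4-oxocyclohexa-2,5-dienylidene rings, C8 and C8' as in 14 (formed in the flask, not isolated) | COC1=CC(=C[C@@H](CO)[C@](O)(CO)C=C2C=CC(=O)C(OC)=C2)C=CC1=O | intermediate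
16 | (7R,8S,7'S,8'R)-1-hydroxypinoresinol, (1S,2R,5R,6S)-2,6-bis(4-hydroxy-3-methoxyphenyl)-3,7-dioxabicyclo[3.3.0]octan-1-ol | COc1cc([C@H]2OC[C@]3(O)[C@@H](c4ccc(O)c(OC)c4)OC[C@H]23)ccc1O | intermediate
17 | 1-acetoxypinoresinol 4,4'-di-O-acetate (triacetate of 16) | COc1cc([C@H]2OC[C@]3(OC(C)=O)[C@@H](c4ccc(OC(C)=O)c(OC)c4)OC[C@H]23)ccc1OC(C)=O | intermediate
18 | 1-acetoxypinoresinol, (7R,8S,7'S,8'R) | COc1cc([C@H]2OC[C@]3(OC(C)=O)[C@@H](c4ccc(O)c(OC)c4)OC[C@H]23)ccc1O | target

**Step count**

Total: 12 steps. Longest linear sequence: 11 steps (1 → 18 through steps 1, 2 and 4–12). Dimethyl (S)-malate 5 can also be bought, which would remove step 3.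

**Steps most likely to fail, with fallbacks**

Step 10 (twofold oxidative ring closure). Three processes could go wrong:
- The first-formed p-hydroxybenzylic ether, whose α-alkoxy C–H is more hydridic, may be oxidised further before the second ring has closed.
- The C7' quinone methide may tautomerise to the C7'=C8' styrene, which would lose the C8' centre.
- Facial selectivity at C7 and C7' may be poor.

The fallback drops the need to stop at the ether stage and closes the rings by ionisation instead of by oxidation. It sets out from 14. Treatment with DDQ (4.2 equiv) in dioxane–H2O at rt should take each benzylic carbon through quinone methide, hydration or ring closure, and a second dehydrogenation to the aryl ketone level. This gives the 7,7'-dioxo derivative of 14 F1 (C8 and C8' unchanged, partly present as cyclic hemiketals), which is reduced without purification to limit enolisation at C8'. NaBH4 in MeOH at −20 → 0 °C should give the 7,7'-dihydroxy derivative of 14 F2 as a mixture of C7/C7' epimers, which does not matter because both centres are ionised next. A trace of camphorsulfonic acid in THF at 0 °C → rt should then generate each p-hydroxybenzylic cation, which is captured 5-exo by C9'–OH and C9–OH. This is the classical cyclodehydration of 1,4-diaryl-2,3-bis(hydroxymethyl)butane-1,4-diols to furofurans, with the aryl groups expected on the convex face; the acid exposure is kept short to avoid aryltetralin formation. The fallback comes back to the route at 16.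

Step 7 (quaternary centre at C8). The enolate–carboxylate 11 is aggregated and carries the C8' branch next to the reacting carbon, so alkylation may be slow or incomplete and the enolate may decompose on warming. Upstream, the cis selectivity of the acetalisation in step 6 on the branched acid is also less secure than for malic acid itself. The fallback reverses the order of the two C–C bond formations, so that the quaternary centre is made first on the unbranched substrate. It sets out from 4 and 9 and uses 3.
- Acetalisation of 4 with 9 (cat. TsOH·H2O, cat. H2SO4, pentane, reflux) should give 2-[(2S,4S)-2-tert-butyl-5-oxo-1,3-dioxolan-4-yl]acetic acid F3.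
- Double deprotonation with LiN(SiMe3)2 (2.2 equiv, THF, −78 °C) and alkylation with 3, trans to tert-butyl, should give 2-[(2S,4S)-4-{[4-(benzyloxy)-3-methoxyphenyl]methyl}-2-tert-butyl-5-oxo-1,3-dioxolan-4-yl]acetic acid F4.
- Acid alcoholysis (i-PrOH, HCl, reflux) should open the acetal and esterify both carboxyl groups to diisopropyl (2S)-2-{[4-(benzyloxy)-3-methoxyphenyl]methyl}-2-hydroxybutanedioate F5.
- A second Fráter–Seebach-type alkylation (LiN(SiMe3)2, 2.2 equiv, THF, −78 → −10 °C, then 3) should give diisopropyl (2S,3R)-2,3-bis{[4-(benzyloxy)-3-methoxyphenyl]methyl}-2-hydroxybutanedioate F6. The chelated tertiary alkoxide–enolate is expected to take the electrophile anti to the ester group on the carbinol carbon, as in step 4, and the bulky isopropyl esters reinforce this bias. This facial preference is less secure than in the main sequence, which is why this order is the reserve.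
- LiAlH4 (THF, 0 °C → reflux) reduces both esters.

The fallback comes back to the route at 13.

Step 11 (acetylation of the tertiary bridgehead hydroxyl). The hindered C8–OH may acylate incompletely under conditions mild enough for the rest of the molecule, leaving mixtures of di- and triacetate. The fallback acylates the tertiary alkoxide on a phenol-protected substrate. It sets out from 16. TBSCl and imidazole in DMF at rt should silylate only the two phenols, giving 4,4'-bis-O-(tert-butyldimethylsilyl)-1-hydroxypinoresinol F7. Deprotonation of the tertiary alcohol with LiN(SiMe3)2 (1.1 equiv, THF, −78 °C) and trapping with Ac2O should give 4,4'-bis-O-(tert-butyldimethylsilyl)-1-acetoxypinoresinol F8. Buffered fluoride (Bu4NF, AcOH, THF, 0 °C) then removes the aryl silyl ethers without touching the tertiary acetate. The fallback comes back to the route at 18 and bypasses 17 and step 12.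

**Further compounds**

F1 | step 10 | 7,7'-dioxo derivative of 14: (2S,3S)-2-hydroxy-1,4-bis(4-hydroxy-3-methoxyphenyl)-2,3-bis(hydroxymethyl)butane-1,4-dione | COc1cc(C(=O)[C@@H](CO)[C@](O)(CO)C(=O)c2ccc(O)c(OC)c2)ccc1O
F2 | step 10 | 7,7'-dihydroxy derivative of 14 (mixture of C7 and C7' epimers; C8 and C8' as in 14) | COc1cc(C(O)[C@@H](CO)[C@](O)(CO)C(O)c2ccc(O)c(OC)c2)ccc1O
F3 | step 7 | 2-[(2S,4S)-2-tert-butyl-5-oxo-1,3-dioxolan-4-yl]acetic acid | CC(C)(C)[C@H]1O[C@@H](CC(=O)O)C(=O)O1
F4 | step 7 | 2-[(2S,4S)-4-{[4-(benzyloxy)-3-methoxyphenyl]methyl}-2-tert-butyl-5-oxo-1,3-dioxolan-4-yl]acetic acid | CC(C)(C)[C@H]1O[C@@](Cc2ccc(OCc3ccccc3)c(OC)c2)(CC(=O)O)C(=O)O1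
F5 | step 7 | diisopropyl (2S)-2-{[4-(benzyloxy)-3-methoxyphenyl]methyl}-2-hydroxybutanedioate | CC(C)OC(=O)C[C@@](O)(Cc1ccc(OCc2ccccc2)c(OC)c1)C(=O)OC(C)C
F6 | step 7 | diisopropyl (2S,3R)-2,3-bis{[4-(benzyloxy)-3-methoxyphenyl]methyl}-2-hydroxybutanedioate | CC(C)OC(=O)[C@H](Cc1ccc(OCc2ccccc2)c(OC)c1)[C@@](O)(Cc1ccc(OCc2ccccc2)c(OC)c1)C(=O)OC(C)C
F7 | step 11 | 4,4'-bis-O-(tert-butyldimethylsilyl)-1-hydroxypinoresinol | COc1cc([C@H]2OC[C@]3(O)[C@@H](c4ccc(O[Si](C)(C)C(C)(C)C)c(OC)c4)OC[C@H]23)ccc1O[Si](C)(C)C(C)(C)C
F8 | step 11 | 4,4'-bis-O-(tert-butyldimethylsilyl)-1-acetoxypinoresinol | COc1cc([C@H]2OC[C@]3(OC(C)=O)[C@@H](c4ccc(O[Si](C)(C)C(C)(C)C)c(OC)c4)OC[C@H]23)ccc1O[Si](C)(C)C(C)(C)C
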